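**Retrosynthetic overview**
- No ring is built: both benzene rings are bought. Ring A comes from guaiacol 1, exhaustively brominated to tetrabromoguaiacol 2.
- Ring B comes from 2-amino-4,6-dibromophenol 3, which already carries the hydroxyl and both bromines in the right places. Diazotisation (through diazonium chloride 4) gives the ortho-quinone diazide 5.
- Key disconnection: the diaryl ether C(ring B)–O bond, made last by carbenoid O–H insertion of 5 into the phenol O–H of 2 (through oxonium ylide 6), giving target 7.

Assumption: the target has no stereocentre and no configurationally stable axis, so it is achiral and the route delivers the single constitutional isomer drawn.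

**Step 1**
Reactants: 1 guaiacol (2-methoxyphenol)
Product: 2 3,4,5,6-tetrabromo-2-methoxyphenol
Conditions: Br2 (4.5 equiv), Fe powder (5 mol %), CHCl3, 0 → 50 °C, 12 h; aq NaHSO3 work-up
Reagents that add atoms: bromine, BrBr
Why: Electrophilic aromatic bromination (SEAr): hydroxyl and methoxyl together activate all four free positions, the first three react uncatalysed and FeBr3 formed in situ drives the last one (C3, ortho to OMe), while the mild temperature keeps HBr from cleaving the methyl ether; no stereocenter is formed.

**Step 2**
Reactants: 3 2-amino-4,6-dibromophenol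
Product: 5 2,4-dibromo-6-diazocyclohexa-2,4-dien-1-one, via diazonium chloride 4 (not isolated)
Conditions: NaNO2 (1.05 equiv), 2 M aq HCl/AcOH, 0–5 °C, 30 min; then aq NaOAc to pH 5–6, 0 °C; filter, wash cold, dry in vacuo in the dark
Reagents that add atoms: sodium nitrite, [Na+].[O-]N=O
Why: Diazotisation of the primary arylamine in strongly acidic medium (which suppresses triazene formation) gives the ortho-hydroxy diazonium salt 4, which on buffering loses HCl to the neutral, water-insoluble diazo oxide 5, an ortho-quinone diazide stabilised by its two bromines; no stereocenter is formed.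

**Step 3**
Reactants: 2 3,4,5,6-tetrabromo-2-methoxyphenol; 5 2,4-dibromo-6-diazocyclohexa-2,4-dien-1-one
Product: 7 2,4-dibromo-6-(2,3,4,5-tetrabromo-6-methoxyphenoxy)phenol, via oxonium ylide 6 (not isolated)
Conditions: Rh2(OAc)4 (2 mol %), 2 (1.5 equiv, excess recovered), ClCH2CH2Cl, 60 °C, 5 added by syringe pump over 4 h, dark, Ar
Reagents that add atoms: none
Why: Proposed new method: Rh2(OAc)4 extrudes N2 from 5 to give an electrophilic, catalyst-bound quinoid carbene of divalent rhodium whose carbene carbon is attacked by the phenolic oxygen of 2 (pKa about 6, and with no ring C–H to divert the carbene into C–H functionalisation), and the released oxonium ylide 6 passes its proton to the adjacent phenoxide oxygen with rearomatisation of ring B, so the new C–O bond, the free hydroxyl and both bromines are placed without regiochemical ambiguity; the closest known reaction type is dirhodium-carbenoid O–H insertion of α-diazocarbonyl compounds into phenols, together with quinone-diazide carbene transfer to C–H and N–H bonds, here extended to an ortho-quinone diazide and a hindered, acidic polybromophenol as a diaryl-ether-forming step; no stereocenter is formed.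

**Compound list**
1 | guaiacol (2-methoxyphenol) | COc1ccccc1O | starting material
2 | 3,4,5,6-tetrabromo-2-methoxyphenol (tetrabromoguaiacol) | COc1c(O)c(Br)c(Br)c(Br)c1Br | intermediate
3 | 2-amino-4,6-dibromophenol | Nc1cc(Br)cc(Br)c1O | starting material
4 | 3,5-dibromo-2-hydroxybenzenediazonium chloride | Oc1c(Br)cc(Br)cc1[N+]#N.[Cl-] | intermediate
5 | 2,4-dibromo-6-diazocyclohexa-2,4-dien-1-one (ortho-quinone diazide) | O=C1C(Br)=CC(Br)=CC1=[N+]=[N-] | intermediate
6 | 2,4-dibromo-6-[(2,3,4,5-tetrabromo-6-methoxyphenyl)oxonio]phenolate (oxonium ylide) | COc1c(Br)c(Br)c(Br)c(Br)c1[OH+]c1cc(Br)cc(Br)c1[O-] | intermediate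
7 | 2,4-dibromo-6-(2,3,4,5-tetrabromo-6-methoxyphenoxy)phenol | COc1c(Br)c(Br)c(Br)c(Br)c1Oc1cc(Br)cc(Br)c1O | target

**Step count and risks**
Total step count: 3. Longest linear sequence: 2 steps (1 → 2 → 7, or 3 → 5 → 7).

The three steps most likely to fail, most risky first:

Step 3 (the proposed new step). The risks are carbene dimerisation or oligomerisation through the oxygen of unreacted 5, a second insertion into the hydroxyl of the product, photochemical Wolff rearrangement, and sluggish attack by the hindered, weakly nucleophilic phenol. Slow addition, excess 2 and exclusion of light are meant to counter these. The fallback uses known chemistry only, sets out from 2 and comes back at 7. Purchased 1-(benzyloxy)-2-iodobenzene is oxidised with mCPBA/TsOH·H2O in MeCN to 1-(benzyloxy)-2-[hydroxy(tosyloxy)iodo]benzene F1, which is not isolated. It is trapped with 1,3,5-trimethoxybenzene to give [2-(benzyloxy)phenyl](2,4,6-trimethoxyphenyl)iodonium tosylate F2. Compound 2 is deprotonated with t-BuOK in THF and arylated with F2 at 25–40 °C. This is metal-free ligand coupling at trivalent iodine, a method established for hindered bromophenols, with the trimethoxyphenyl group as the ligand that is not transferred. It gives 1-(benzyloxy)-2-(2,3,4,5-tetrabromo-6-methoxyphenoxy)benzene F3. BCl3/pentamethylbenzene in CH2Cl2 at −78 °C removes the benzyl group without touching the methyl ether or any C–Br bond, giving 2-(2,3,4,5-tetrabromo-6-methoxyphenoxy)phenol F4. Br2 (2.05 equiv) in AcOH at 20 °C then brominates ring B para and ortho to its free hydroxyl (ring A has no C–H left) and delivers 7.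

Step 2. Compound 5 is a diazo oxide and is sensitive to light, heat and possibly shock, so it should be made on a scale of a few millimoles, kept cold and dark, and used promptly. Triazene formation or partial hydrolysis would lower the yield. The fallback sets out from 3 and comes back at 5, and it avoids ever handling neat 5. Non-aqueous diazotisation (t-BuONO, HBF4·OEt2, THF, −10 °C, then Et2O) precipitates the storable salt 3,5-dibromo-2-hydroxybenzenediazonium tetrafluoroborate F5. Just before the coupling, a cold CH2Cl2 suspension of F5 is shaken with aqueous NaHCO3, the organic layer is dried, and the resulting solution of 5 is fed directly into step 3.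

Step 1. The fourth bromination (C3) may stall at the tribromide, and forcing it may cleave the methyl ether. The fallback sets out from 1 and comes back at 2, and it accepts the ether cleavage deliberately. Guaiacol is brominated under forcing, demethylating conditions (Br2 5 equiv, AcOH, 25 → 80 °C, then 48% HBr, reflux; NaHSO3 work-up, which also reduces any ortho-quinone formed) to 3,4,5,6-tetrabromobenzene-1,2-diol (tetrabromocatechol) F6, a compound that can also be bought. Desymmetrising mono-O-methylation (MeI 1.0 equiv, Li2CO3 1.0 equiv, DMF, 40 °C) then returns 2; the selectivity rests on the monoanion of F6 being more acidic than 2.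

**Further compounds**
F1 | step 3 | 1-(benzyloxy)-2-[hydroxy(tosyloxy)iodo]benzene | Cc1ccc(cc1)S(=O)(=O)OI(O)c1ccccc1OCc1ccccc1
F2 | step 3 | [2-(benzyloxy)phenyl](2,4,6-trimethoxyphenyl)iodonium 4-methylbenzenesulfonate | COc1cc(OC)c([I+]c2ccccc2OCc2ccccc2)c(OC)c1.Cc1ccc(cc1)S(=O)(=O)[O-]
F3 | step 3 | 1-(benzyloxy)-2-(2,3,4,5-tetrabromo-6-methoxyphenoxy)benzene | COc1c(Br)c(Br)c(Br)c(Br)c1Oc1ccccc1OCc1ccccc1
F4 | step 3 | 2-(2,3,4,5-tetrabromo-6-methoxyphenoxy)phenol | COc1c(Br)c(Br)c(Br)c(Br)c1Oc1ccccc1O
F5 | step 2 | 3,5-dibromo-2-hydroxybenzenediazonium tetrafluoroborate | Oc1c(Br)cc(Br)cc1[N+]#N.F[B-](F)(F)F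
F6 | step 1 | 3,4,5,6-tetrabromobenzene-1,2-diol (tetrabromocatechol) | Oc1c(O)c(Br)c(Br)c(Br)c1Br
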